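**Plan**

- Retrosynthesis: the acetate is traced back to a silyl ether. The lactone bonds C2–C3 and C2–O1 are then cut together, releasing carbon monoxide and leaving an allenol. Next come C4–C5 and C3–CH3 (one formaldehyde carbon each), and last the side-chain bond C13'–C14' (acetylide plus epoxide).
- Forward: the C18 chain is joined first and the triple bond is walked to the far terminus. Two formaldehyde units then turn the terminal alkyne into a 2-alkylbuta-2,3-dien-1-ol. The butenolide, the only ring, is closed by uptake of CO, and the silyl ether is exchanged for the acetate.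
- Enabling feature: ring atoms O1, C2(=O), C3(CH3)=C4(chain) and C5H2 are exactly a 2-alkylbuta-2,3-dien-1-ol (C5H2–OH, C4, central carbon = C3, terminal CH2 = the C3 methyl) plus one CO (C2).
- Stereochemistry: the single S carbinol centre comes from (S)-propylene oxide, which is opened at its CH2. No later step breaks a bond at that carbon.

Key step: step 7

Remark: paraformaldehyde (step 4) and formalin (step 6) are both counted as formaldehyde 7. The organoindium of step 6 is drawn as the monoalkylindium dibromide, the simplest member of the sesquibromide mixture that indium metal gives with a propargylic bromide.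

**Step 1**
Reactants: 1 1-pentadecyne; 2 (S)-propylene oxide
Product: 4 (2S)-octadec-4-yn-2-ol, via lithium pentadecynide 3 (not isolated)
Conditions: n-BuLi, THF, −78 °C; then 2, DMPU, −78 °C → rt
Reagents that add atoms: none
Why: Deprotonation gives the alkynyllithium, which opens the terminal epoxide by SN2 attack at the unhindered CH2 (alkynylation of an epoxide), so the C–O stereocentre of 2 is carried into 4 unchanged as S.

**Step 2**
Reactants: 4 (2S)-octadec-4-yn-2-ol
Product: 5 (2S)-octadec-17-yn-2-ol
Conditions: KH, H2N(CH2)3NH2, THF, 0 °C → rt
Reagents that add atoms: none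
Why: Alkyne zipper reaction, in which potassium 3-aminopropylamide moves the triple bond thirteen positions through reversible propargyl/allenyl deprotonations until it is trapped as the terminal acetylide, while the carbinol carbon, held as its alkoxide, is not deprotonated and should keep the S configuration.

**Step 3**
Reactants: 5 (2S)-octadec-17-yn-2-ol
Product: 6 tert-butyl(dimethyl){[(2S)-octadec-17-yn-2-yl]oxy}silane
Conditions: TBSCl, imidazole, DMF, rt
Reagents that add atoms: tert-butyldimethylsilyl chloride, CC(C)(C)[Si](C)(C)Cl
Why: Imidazole-promoted silylation of a secondary alcohol, giving an ether that should withstand the organolithium, Appel, indium and carbonylation conditions that follow.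

**Step 4**
Reactants: 6 tert-butyl(dimethyl){[(2S)-octadec-17-yn-2-yl]oxy}silane; 7 formaldehyde (as paraformaldehyde)
Product: 9 (18S)-18-[(tert-butyldimethylsilyl)oxy]nonadec-2-yn-1-ol, via lithium alkynide 8 (not isolated)
Conditions: n-BuLi, THF, −78 °C; then (CH2O)n, −78 °C → rt
Reagents that add atoms: none
Why: Addition of a lithium acetylide to formaldehyde (hydroxymethylation of a terminal alkyne) gives the primary propargylic alcohol, and the silyl ether is inert to n-BuLi at low temperature.

**Step 5**
Reactants: 9 (18S)-18-[(tert-butyldimethylsilyl)oxy]nonadec-2-yn-1-ol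
Product: 10 {[(2S)-19-bromononadec-17-yn-2-yl]oxy}(tert-butyl)dimethylsilane
Conditions: CBr4, PPh3, CH2Cl2, 0 °C
Reagents that add atoms: carbon tetrabromide, BrC(Br)(Br)Br
Why: Appel reaction, in which the primary propargylic alcohol is activated as an alkoxyphosphonium ion and displaced by bromide under near-neutral conditions that should leave the secondary silyl ether intact.

**Step 6**
Reactants: 10 {[(2S)-19-bromononadec-17-yn-2-yl]oxy}(tert-butyl)dimethylsilane; 7 formaldehyde (as 37% aqueous solution)
Product: 12 2-[(15S)-15-[(tert-butyldimethylsilyl)oxy]hexadecyl]buta-2,3-dien-1-ol, via propargylindium dibromide 11 (not isolated)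
Conditions: In powder, 37% aq. HCHO, THF/H2O, rt
Reagents that add atoms: none
Why: Indium-mediated Barbier-type reaction, in which the propargylic organoindium adds to formaldehyde through an SE2' transition state at the alkyl-bearing gamma carbon, the known preference for gamma-substituted propargyl bromides, and so should give the 2-substituted buta-2,3-dien-1-ol.

**Step 7**
Reactants: 12 2-[(15S)-15-[(tert-butyldimethylsilyl)oxy]hexadecyl]buta-2,3-dien-1-ol; 13 carbon monoxide
Product: 14 4-[(15S)-15-[(tert-butyldimethylsilyl)oxy]hexadecyl]-3-methylfuran-2(5H)-one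
Conditions: Ru3(CO)12 (2 mol %), CO (10 atm), Et3N, 1,4-dioxane, 100 °C
Reagents that add atoms: none
Why: The O–H bond of 12 should add to a zerovalent ruthenium carbonyl with help from Et3N, and CO insertion should give an alkoxycarbonyl ruthenium hydride whose acyl carbon is passed intramolecularly to the central sp carbon of the allene, forming C2–C3 and an allylruthenium; hydrogen transfer to the unsubstituted CH2 terminus then makes the C3 methyl and leaves the C3=C4 alkene conjugated (hydroxyl-directed hydrometalation of the terminal C=C, CO insertion into the vinyl–Ru bond and lactonisation would lead to the same product). The closest known reaction type is the Ru3(CO)12/Et3N-catalysed carbonylative lactonisation of allenyl alcohols, which turns buta-2,3-dien-1-ols into 3-methylfuran-2(5H)-ones. The one ring (O1, C2, C3, C4, C5) closes as a carbonylative (4+1) annulation, a five-membered closure that is endo to the proximal C=C and exo to the distal one. No stereocentre is formed, and the remote silyloxy stereocentre is not touched. The step needs CO at the central allene carbon and hydrogen at the terminal one: the one-carbon tether between OH and allene permits only this five-membered acyl transfer, the terminus is unsubstituted, and the resulting tetrasubstituted alkene is conjugated with the lactone carbonyl, so a six-membered lactone or a 2,5-dihydrofuran from direct O-cyclisation should not compete under CO pressure.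

**Step 8**
Reactants: 14 4-[(15S)-15-[(tert-butyldimethylsilyl)oxy]hexadecyl]-3-methylfuran-2(5H)-one
Product: 15 4-[(15S)-15-hydroxyhexadecyl]-3-methylfuran-2(5H)-one
Conditions: HF·pyridine, THF, 0 °C → rt
Reagents that add atoms: none
Why: Fluoride-driven cleavage of the Si–O bond (desilylation) under mildly acidic conditions that avoid base-mediated deprotonation at C5 of the butenolide, with the C–O bond of the stereocentre left unbroken.

**Step 9**
Reactants: 15 4-[(15S)-15-hydroxyhexadecyl]-3-methylfuran-2(5H)-one
Product: 16 (2S)-16-(4-methyl-5-oxo-2,5-dihydrofuran-3-yl)hexadecan-2-yl acetate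
Conditions: Ac2O, pyridine, DMAP (cat.), CH2Cl2, 0 °C → rt
Reagents that add atoms: acetic anhydride, CC(=O)OC(C)=O
Why: DMAP-catalysed acylation of the secondary alcohol by acetic anhydride, which reacts only at the O–H bond and therefore retains the S configuration.

**Compound list**

1 | 1-pentadecyne | C#CCCCCCCCCCCCCC | starting material
2 | (S)-propylene oxide | C[C@H]1CO1 | starting material
3 | lithium pentadecynide | [Li]C#CCCCCCCCCCCCCC | intermediate
4 | (2S)-octadec-4-yn-2-ol | CCCCCCCCCCCCCC#CC[C@H](C)O | intermediate
5 | (2S)-octadec-17-yn-2-ol | C#CCCCCCCCCCCCCCC[C@H](C)O | intermediate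
6 | tert-butyl(dimethyl){[(2S)-octadec-17-yn-2-yl]oxy}silane | C#CCCCCCCCCCCCCCC[C@H](C)O[Si](C)(C)C(C)(C)C | intermediate
7 | formaldehyde | C=O | starting material
8 | lithium (17S)-17-[(tert-butyldimethylsilyl)oxy]octadec-1-yn-1-ide | [Li]C#CCCCCCCCCCCCCCC[C@H](C)O[Si](C)(C)C(C)(C)C | intermediate
9 | (18S)-18-[(tert-butyldimethylsilyl)oxy]nonadec-2-yn-1-ol | OCC#CCCCCCCCCCCCCCC[C@H](C)O[Si](C)(C)C(C)(C)C | intermediate
10 | {[(2S)-19-bromononadec-17-yn-2-yl]oxy}(tert-butyl)dimethylsilane | BrCC#CCCCCCCCCCCCCCC[C@H](C)O[Si](C)(C)C(C)(C)C | intermediate
11 | {(18S)-18-[(tert-butyldimethylsilyl)oxy]nonadec-2-yn-1-yl}indium dibromide | Br[In](Br)CC#CCCCCCCCCCCCCCC[C@H](C)O[Si](C)(C)C(C)(C)C | intermediate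
12 | 2-[(15S)-15-[(tert-butyldimethylsilyl)oxy]hexadecyl]buta-2,3-dien-1-ol | C=C=C(CO)CCCCCCCCCCCCCC[C@H](C)O[Si](C)(C)C(C)(C)C | intermediate
13 | carbon monoxide | [C-]#[O+] | starting material
14 | 4-[(15S)-15-[(tert-butyldimethylsilyl)oxy]hexadecyl]-3-methylfuran-2(5H)-one | CC1=C(CCCCCCCCCCCCCC[C@H](C)O[Si](C)(C)C(C)(C)C)COC1=O | intermediate
15 | 4-[(15S)-15-hydroxyhexadecyl]-3-methylfuran-2(5H)-one | CC1=C(CCCCCCCCCCCCCC[C@H](C)O)COC1=O | intermediate
16 | (2S)-16-(4-methyl-5-oxo-2,5-dihydrofuran-3-yl)hexadecan-2-yl acetate | CC(=O)O[C@@H](C)CCCCCCCCCCCCCCC1=C(C)C(=O)OC1 | target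

Total step count: 9. Longest linear sequence: 9 steps (1 → 16).

**Steps most likely to fail**

1. Step 7. The catalyst may turn over slowly with a 2-alkyl-substituted allenol. Cycloisomerisation by O-attack on the allene terminus, or oligomerisation of the allene, could then outrun CO uptake. The fallback sets out from alkyne 6 and rejoins at butenolide 14, forming the C3=C4 bond instead of C2–C3 and C2–O1. Gold-catalysed oxidative acyloxylation of the terminal alkyne would be run with 2-(diethoxyphosphoryl)propanoic acid, 8-methylquinoline N-oxide and Ph3PAuNTf2 (a monovalent gold catalyst) in chlorobenzene. This should give (17S)-17-[(tert-butyldimethylsilyl)oxy]-2-oxooctadecyl 2-(diethoxyphosphoryl)propanoate F1 by trapping of the alpha-oxo gold carbene with the acid. An intramolecular Horner–Wadsworth–Emmons reaction under Masamune–Roush conditions (LiCl, DBU, MeCN) should then close the ring onto the ketone and deliver 14.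

2. Step 6. Regiocontrol in the SE2' addition may be lost, with bond formation at the propargylic instead of the allenic carbon. Reductive debromination or Wurtz-type coupling of the very lipophilic bromide on the indium surface in a partly aqueous medium is also possible. The fallback sets out from propargylic alcohol 9 and rejoins at allenol 12. Methyl chloroformate and pyridine in CH2Cl2 would give (18S)-18-[(tert-butyldimethylsilyl)oxy]nonadec-2-yn-1-yl methyl carbonate F2. Carbonylation with carbon monoxide 13 in MeOH, using zerovalent palladium formed from Pd(OAc)2 and PPh3 at about 50 °C, should proceed through an allenylpalladium intermediate to methyl 2-[(15S)-15-[(tert-butyldimethylsilyl)oxy]hexadecyl]buta-2,3-dienoate F3. 1,2-Reduction with i-Bu2AlH in CH2Cl2 at −78 °C would give 12.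

3. Step 2. The thirteen-position migration may stall if the dipotassium salt of the long-chain alkynol precipitates. Configurational purity could also erode if the triple bond transiently reaches the carbinol. The fallback sets out from epoxide 2 and rejoins at alkynol 5, placing the terminal alkyne by C–C bond formation instead of isomerisation. 1-(Trimethylsilyl)propyne would be lithiated with n-BuLi in THF to [3-(trimethylsilyl)prop-2-yn-1-yl]lithium F4. Alkylation with an excess of 1,12-dibromododecane should give (15-bromopentadec-1-yn-1-yl)trimethylsilane F5. Magnesium in THF would convert this into [15-(trimethylsilyl)pentadec-14-yn-1-yl]magnesium bromide F6. CuI-catalysed opening of 2 at its CH2 should give (2S)-18-(trimethylsilyl)octadec-17-yn-2-ol F7 with the S centre intact. K2CO3 in MeOH would remove the C-silyl group to give 5.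

**Further compounds**

F1 | step 7 | (17S)-17-[(tert-butyldimethylsilyl)oxy]-2-oxooctadecyl 2-(diethoxyphosphoryl)propanoate | CCOP(=O)(OCC)C(C)C(=O)OCC(=O)CCCCCCCCCCCCCC[C@H](C)O[Si](C)(C)C(C)(C)C
F2 | step 6 | (18S)-18-[(tert-butyldimethylsilyl)oxy]nonadec-2-yn-1-yl methyl carbonate | COC(=O)OCC#CCCCCCCCCCCCCCC[C@H](C)O[Si](C)(C)C(C)(C)C
F3 | step 6 | methyl 2-[(15S)-15-[(tert-butyldimethylsilyl)oxy]hexadecyl]buta-2,3-dienoate | C=C=C(C(=O)OC)CCCCCCCCCCCCCC[C@H](C)O[Si](C)(C)C(C)(C)C
F4 | step 2 | [3-(trimethylsilyl)prop-2-yn-1-yl]lithium | [Li]CC#C[Si](C)(C)C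
F5 | step 2 | (15-bromopentadec-1-yn-1-yl)trimethylsilane | C[Si](C)(C)C#CCCCCCCCCCCCCCBr
F6 | step 2 | [15-(trimethylsilyl)pentadec-14-yn-1-yl]magnesium bromide | C[Si](C)(C)C#CCCCCCCCCCCCCC[Mg]Br
F7 | step 2 | (2S)-18-(trimethylsilyl)octadec-17-yn-2-ol | C[Si](C)(C)C#CCCCCCCCCCCCCCC[C@H](C)O
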